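Counted with whatever complexes hold, [Z] + [Q] stays at the charge, so every [Q] below is also a reading of [Z].

| flask | Z | E | time |
|---|---|---|---|
| dawn | 0.150 M | 3.00 × 10⁻⁴ M |  |
| dusk | 0.0600 M | 3.00 × 10⁻⁴ M |  |
| winter | 0.150 M | 9.00 × 10⁻⁴ M |  |
| autumn | 0.600 M | 3.00 × 10⁻⁴ M | 14 min |

- dawn run (time / min: [Q] / M): 0.62: 0.0056; 1.9: 0.0131; 3.6: 0.0227; 5.7: 0.0331; 8.2: 0.0424; 11: 0.0506; 14: 0.0586
- dusk run (time / min: [Q] / M): 0.62: 0.0018; 1.9: 0.0058; 3.6: 0.0099; 5.7: 0.0141; 8.2: 0.0190; 11: 0.0232; 14: 0.0275
- winter run (time / min: [Q] / M): 0.62: 0.0136; 1.9: 0.0342; 3.6: 0.0500; 5.7: 0.0672; 8.2: 0.0807; 11: 0.0908; 14: 0.1023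

(readings scatter by 8 × 10⁻⁴ M)

- Overall: Z -> Q, with E as catalyst.
- Constant volume, constant temperature.
- What is held in complexes is read along with the free species.
- An order is taken over about fifteen percent of the charge, up and down.

- how the opening rate goes with [Z] round the charge of the dawn run: the exponent of the rate at two percent of Z gone to Q (one fixed amount of Q, the same in the runs compared)
- how the opening rate goes with [E] round the charge of the dawn run: the exponent of the rate at two percent of Z gone to Q
- the dusk run starts with 0.0900 M less of Z than the dawn run, and with no Q. Compared where both hold the same amount of Z, once fifteen percent of what the dusk run was charged with has turned into Q, is the dusk run faster, slower or alike (within a tenth)?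
- Q in the autumn run at 14 min, as a share of the Z charged

Read across the table, the winter run at 1.9 min holds 0.0342 M of Q and the dawn run at 5.7 min holds 0.0331 M. With 3.00 times the E, the winter run needs about a third of the time, which reads as an order of 1 in [E].

Read down the dawn column, the rate sinks from 0.00903 M/min over the first row to 0.00267 M/min over the last, while Z loses 39.1% of its charge. Q therefore seems to brake the flask.

Take the drag W = [Z]/rate at the E of the dawn run. Near the start W stands at an opening value A, as in a first-order decay; later it grows with [Q]. Joining the two ends gives W = A(1 + b[Q]). With L = ln(charge/[Z]) and G = charge·L − [Q], integration gives t = A(L + bG).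

The last rows give L = 0.495 and G = 0.0157 M for the dawn run, and L = 0.613 and G = 0.00929 M for the dusk run. Both runs have the same E and stand at 14 min in these rows, so L + bG must come out equal in them, and the readings give b = 18.3 /M, the brake, the share of A that the drag gains per unit of [Q], and A = 17.9 min.

At one fixed [Q], this form makes the rate proportional to [Z], an order of 1. The dusk run reaches 15% at 0.00900 M of Q; the dawn run, at the same [Z], holds 0.0990 M by the balance. Their drags stand at 2.42 to one, so the dusk run is reckoned faster.

The autumn run has the E of the dawn run. With L = 0.288, it is reckoned to reach a quarter of its charge, 0.150 M, at 12.5 min. Its rate there, 0.00672 M/min, held on to 14 min, brings the share to 26.6%.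

The forecast, below this reckoning on the order in [Z] and on the share, gave 0.95, 1, faster and 25%, on the ground that “Rate falls far faster than Z does, so Q inhibits”. The flask gives 0.94, 1.0, faster and 26.7%.

    E + Z ⇌ EZ, settled at all times (13.40 /M)
    EZ + Z ⇌ EZ2, settled at all times (11.00 /M)
    EZ2 → Q + EZ (612.0 /min)
    E + Q ⇌ EQ, settled at all times (20.50 /M)
    2 Z ⇌ Z2, settled at all times (164.0 /M)

Carried to the winter run and scaled by its E, the same A and b put a quarter of the charge at 2.33 min, and that run stood there at 2.30 min. The brake is EQ, a case of product inhibition. At equal [Z], the rate of the dusk run over the dawn run stands at 2.4, and that lead is due to the pairing of E + Q to EQ. In the simulated run without the pairing, the two go alike, at a ratio of 1.0.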